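**Plan**

- Retrosynthesis: the furan ring is cut at O1–C2 and C2–C3. C2 is the only carbon lying between O1 and the aryl-bearing C3, so O1–C7a–C3a–C3 maps onto an ortho-quinone methide of the benzo ring and C2 onto the carbanion carbon of a sulfonium ylide that already carries the three-carbon ester chain as an enoate.
- The quinone methide precursor is cut at C3–C1' (aryl–CH) into an aryllithium of the 3,5-dimethoxy-2,4-dimethylphenyl ring and a 2-hydroxybenzaldehyde. The benzhydrol is activated as its p-tolyl sulfone so that the quinone methide is released by the same mild base that forms the ylide.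
- Forward: 2,6-dimethoxytoluene → meta-bromide → ring methylation (formylation, reduction) → aryllithium addition → sulfone → [4+1] annulation, which closes the dihydrofuran (the only ring formed) → DDQ aromatisation → enoate hydrogenation → demethylation.
- Stereochemistry: the target has no stereocentre. The trans C2/C3 centres made in the annulation are racemic and are erased by the dehydrogenation.
- The ylide is the crotonate-derived one and not a β-keto-ester ylide: it has no second acidic methylene between two carbonyl groups, and it leaves a C=C to hydrogenate instead of a ketone to deoxygenate beside an electron-rich benzofuran.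

Key step: step 8

Assumption: the target is drawn without stereodescriptors, so the hindered C3–C1' aryl axis is taken as configurationally unspecified and no control of it is attempted.

**Route**

Step 1
Reactants: 1 2,6-dimethoxytoluene
Product: 3 5-bromo-1,3-dimethoxy-2-methylbenzene, via aryl pinacol boronate 2 (not isolated)
Conditions: [Ir(OMe)(cod)]2 (1.5 mol %), 4,4'-di-tert-butyl-2,2'-bipyridine (3 mol %), B2pin2 (1.0 equiv), THF, 80 °C; evaporate; CuBr2 (2.5 equiv), MeOH/H2O 1:1, 80 °C
Reagents that add atoms: CuBr2, Br[Cu]Br (the bromine of 3); bis(pinacolato)diboron, CC1(C)OB(OC1(C)C)B1OC(C)(C)C(C)(C)O1 (the boryl group of 2 only)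
Why: Sterically controlled iridium-catalysed arene C–H borylation selects the only ring C–H without an ortho substituent (C4, meta to both methoxy groups), and copper-mediated bromodeboronation then puts bromine at this position, which electrophilic bromination (directed ortho/para to the methoxy groups) cannot reach.

Step 2
Reactants: 3 5-bromo-1,3-dimethoxy-2-methylbenzene
Product: 4 6-bromo-2,4-dimethoxy-3-methylbenzaldehyde
Conditions: Cl2CHOMe (1.3 equiv), TiCl4 (2.2 equiv), CH2Cl2, 0 °C → rt; ice/H2O
Reagents that add atoms: dichloromethyl methyl ether, COC(Cl)Cl (formyl carbon); water, O (formyl oxygen on hydrolysis)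
Why: Rieche formylation (electrophilic aromatic substitution) can only take place at the two equivalent free positions, each ortho to one methoxy group and para to the other, so a single aldehyde should result.

Step 3
Reactants: 4 6-bromo-2,4-dimethoxy-3-methylbenzaldehyde
Product: 5 1-bromo-3,5-dimethoxy-2,4-dimethylbenzene
Conditions: Et3SiH (3 equiv), CF3CO2H, CH2Cl2, 0 °C → rt
Reagents that add atoms: none
Why: Ionic hydrogenation: the methoxy-stabilised benzylic cation formed from the protonated aldehyde, and then from the benzylic alcohol, is trapped twice by Et3SiH, which turns CHO into CH3 and leaves the aryl bromide untouched.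

Step 4
Reactants: 6 2,4-dimethoxy-6-methylbenzaldehyde
Product: 7 2-hydroxy-4-methoxy-6-methylbenzaldehyde
Conditions: BCl3 (1.2 equiv), CH2Cl2, −78 → 0 °C; H2O
Reagents that add atoms: none
Why: Chelation-controlled Lewis-acid ether cleavage: BCl3 bound to the formyl oxygen removes only the methyl group of the ortho methoxy group, the para one being out of reach.

Step 5
Reactants: 5 1-bromo-3,5-dimethoxy-2,4-dimethylbenzene; 7 2-hydroxy-4-methoxy-6-methylbenzaldehyde
Product: 10 2-[(3,5-dimethoxy-2,4-dimethylphenyl)(hydroxy)methyl]-5-methoxy-3-methylphenol (racemic), via aryllithium 8 (not isolated), via sodium phenoxide 9 (not isolated)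
Conditions: 5, n-BuLi (1.05 equiv), THF, −78 °C; 7 (1.2 equiv), NaH (1.2 equiv), THF, 0 °C, transferred into the aryllithium, −78 → 0 °C; sat. aq NH4Cl, 0 °C; crude product taken on
Reagents that add atoms: none
Why: Bromine–lithium exchange gives the aryllithium, which adds 1,2 to the formyl group of the aldehyde whose acidic phenol has been masked beforehand as the sodium phenoxide, so that no aryllithium is quenched; the carbinol centre forms racemic, which is of no consequence because this carbon becomes sp2 in the quinone methide.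

Step 6
Reactants: 10 2-[(3,5-dimethoxy-2,4-dimethylphenyl)(hydroxy)methyl]-5-methoxy-3-methylphenol
Product: 11 2-[(3,5-dimethoxy-2,4-dimethylphenyl)(4-methylbenzenesulfonyl)methyl]-5-methoxy-3-methylphenol (racemic)
Conditions: p-TolSO2Na (2 equiv), HCO2H, THF/H2O, rt
Reagents that add atoms: sodium 4-methylbenzenesulfinate, Cc1ccc(cc1)S(=O)[O-].[Na+]
Why: Acid-promoted SN1 substitution: the benzhydrol, activated by the ortho-hydroxy and para-methoxy groups, ionises to the benzylic cation (protonated quinone methide), which the sulfinate captures at sulfur to give a bench-stable sulfone that fragments to the quinone methide under mild base.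

Step 7
Reactants: 12 methyl (2E)-4-bromobut-2-enoate
Product: 13 [(2E)-4-methoxy-4-oxobut-2-en-1-yl]dimethylsulfonium bromide
Conditions: Me2S (3 equiv), acetone, rt, dark
Reagents that add atoms: dimethyl sulfide, CSC
Why: SN2 alkylation of dimethyl sulfide by the primary allylic bromide gives the crystalline sulfonium salt and leaves the alkene geometry untouched.

Step 8
Reactants: 11 2-[(3,5-dimethoxy-2,4-dimethylphenyl)(4-methylbenzenesulfonyl)methyl]-5-methoxy-3-methylphenol; 13 [(2E)-4-methoxy-4-oxobut-2-en-1-yl]dimethylsulfonium bromide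
Product: 17 methyl (2E)-3-[trans-3-(3,5-dimethoxy-2,4-dimethylphenyl)-6-methoxy-4-methyl-2,3-dihydro-1-benzofuran-2-yl]prop-2-enoate (racemic; 2S,3R enantiomer drawn), via sulfonium ylide 14 (not isolated), via ortho-quinone methide 15 (not isolated), via phenoxide sulfonium betaine 16 (not isolated)
Conditions: 13 (1.5 equiv), Cs2CO3 (3 equiv), MeCN, 0 °C → rt; 11 added last in portions
Reagents that add atoms: none
Why: Cs2CO3 converts 13 into the ester-conjugated allylic ylide 14 and deprotonates phenol 11, whose phenoxide expels p-toluenesulfinate (1,4-elimination) to give ortho-quinone methide 15, its formation being helped by the methoxy group para to the methide carbon. The sulfur-bearing carbon of 14 adds to the exocyclic methide carbon (the future C3), which restores the arene and gives betaine 16; the phenoxide then displaces dimethyl sulfide at that same carbon in a 5-exo-tet SN2 closure, so that C2–C3 and O1–C2 form in one flask. The closest known reactions are the [4+1] annulation of ortho-quinone methides released from 2-(1-tosylalkyl)phenols with stabilised sulfonium ylides, and the [4+1] annulation of 1-oxadienes with crotonate-derived sulfonium ylides to trans-2-alkenyl-2,3-dihydrofurans. The new stereocentres C2 and C3 are set trans by the substrate itself, because ring closure runs through the betaine conformer that keeps the C3 aryl and the C2 alkenyl group on opposite faces of the forming ring; both centres are racemic and are erased in step 9, so the diastereoselectivity does not matter. The step needs attack through the α-carbon of the ambident ylide and C–C before C–O bond formation: α-attack is the normal mode of these ylides toward conjugate acceptors, the hindered phenoxide of 11 should collapse to the quinone methide faster than it can be allylated by 13, and the enoate ylide avoids the second acidic site that a β-keto-ester ylide would carry.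

Step 9
Reactants: 17 methyl (2E)-3-[trans-3-(3,5-dimethoxy-2,4-dimethylphenyl)-6-methoxy-4-methyl-2,3-dihydro-1-benzofuran-2-yl]prop-2-enoate
Product: 18 methyl (2E)-3-[3-(3,5-dimethoxy-2,4-dimethylphenyl)-6-methoxy-4-methyl-1-benzofuran-2-yl]prop-2-enoate
Conditions: DDQ (1.5 equiv), 1,4-dioxane, 80 °C
Reagents that add atoms: none
Why: DDQ dehydrogenation: hydride abstraction from the doubly benzylic C3–H (the cation is stabilised through C3a by the 6-methoxy group) followed by loss of the C2 proton aromatises the furan ring and erases both stereocentres.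

Step 10
Reactants: 18 methyl (2E)-3-[3-(3,5-dimethoxy-2,4-dimethylphenyl)-6-methoxy-4-methyl-1-benzofuran-2-yl]prop-2-enoate
Product: 19 methyl 3-[3-(3,5-dimethoxy-2,4-dimethylphenyl)-6-methoxy-4-methyl-1-benzofuran-2-yl]propanoate
Conditions: H2 (1 atm), 10% Pd/C, EtOAc, rt
Reagents that add atoms: none
Why: Heterogeneous catalytic hydrogenation saturates the disubstituted conjugated enoate C=C, whereas the tetrasubstituted C2=C3 bond of the aromatic furan ring should not be reduced at 1 atm and room temperature.

Step 11
Reactants: 19 methyl 3-[3-(3,5-dimethoxy-2,4-dimethylphenyl)-6-methoxy-4-methyl-1-benzofuran-2-yl]propanoate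
Product: 21 talarominine A (methyl 3-[3-(3,5-dihydroxy-2,4-dimethylphenyl)-6-hydroxy-4-methyl-1-benzofuran-2-yl]propanoate), via triphenol carboxylic acid 20 (not isolated)
Conditions: BBr3 (8 equiv), CH2Cl2, −78 °C → rt; then MeOH, 60 °C
Reagents that add atoms: methanol, CO (the ester methoxy group)
Why: BBr3 cleaves the three aryl methyl ethers (Lewis-acid ether cleavage) and also the ester O–methyl bond, and the HBr released on addition of methanol then returns acid 20 to the methyl ester by Fischer esterification, which does not methylate phenols.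

**Compound list**

1 | 2,6-dimethoxytoluene (1,3-dimethoxy-2-methylbenzene) | COc1cccc(OC)c1C | starting material
2 | 2-(3,5-dimethoxy-4-methylphenyl)-4,4,5,5-tetramethyl-1,3,2-dioxaborolane | COc1cc(cc(OC)c1C)B1OC(C)(C)C(C)(C)O1 | intermediate (not isolated)
3 | 5-bromo-1,3-dimethoxy-2-methylbenzene | COc1cc(Br)cc(OC)c1C | intermediate
4 | 6-bromo-2,4-dimethoxy-3-methylbenzaldehyde | COc1cc(Br)c(C=O)c(OC)c1C | intermediate
5 | 1-bromo-3,5-dimethoxy-2,4-dimethylbenzene | COc1cc(Br)c(C)c(OC)c1C | intermediate
6 | 2,4-dimethoxy-6-methylbenzaldehyde | COc1cc(C)c(C=O)c(OC)c1 | starting material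
7 | 2-hydroxy-4-methoxy-6-methylbenzaldehyde | COc1cc(C)c(C=O)c(O)c1 | intermediate
8 | (3,5-dimethoxy-2,4-dimethylphenyl)lithium | [Li]c1cc(OC)c(C)c(OC)c1C | intermediate (not isolated)
9 | sodium 2-formyl-5-methoxy-3-methylphenolate | COc1cc(C)c(C=O)c([O-])c1.[Na+] | intermediate (not isolated)
10 | 2-[(3,5-dimethoxy-2,4-dimethylphenyl)(hydroxy)methyl]-5-methoxy-3-methylphenol (racemic) | COc1cc(C)c(C(O)c2cc(OC)c(C)c(OC)c2C)c(O)c1 | intermediate
11 | 2-[(3,5-dimethoxy-2,4-dimethylphenyl)(4-methylbenzenesulfonyl)methyl]-5-methoxy-3-methylphenol (racemic) | COc1cc(C)c(C(c2cc(OC)c(C)c(OC)c2C)S(=O)(=O)c2ccc(C)cc2)c(O)c1 | intermediate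
12 | methyl (2E)-4-bromobut-2-enoate | COC(=O)/C=C/CBr | starting material
13 | [(2E)-4-methoxy-4-oxobut-2-en-1-yl]dimethylsulfonium bromide | C[S+](C)C/C=C/C(=O)OC.[Br-] | intermediate
14 | dimethylsulfonium (2E)-4-methoxy-4-oxobut-2-en-1-ide (ylide) | C[S+](C)[CH-]/C=C/C(=O)OC | intermediate (not isolated)
15 | 6-[(3,5-dimethoxy-2,4-dimethylphenyl)methylidene]-3-methoxy-5-methylcyclohexa-2,4-dien-1-one (alkene geometry not defined) | COC1=CC(=O)C(=Cc2cc(OC)c(C)c(OC)c2C)C(C)=C1 | intermediate (not isolated)
16 | 2-[(3E)-2-(dimethylsulfonio)-1-(3,5-dimethoxy-2,4-dimethylphenyl)-5-methoxy-5-oxopent-3-en-1-yl]-5-methoxy-3-methylphenolate (betaine, diastereomer mixture) | C[S+](C)C(/C=C/C(=O)OC)C(c1cc(OC)c(C)c(OC)c1C)c1c(C)cc(OC)cc1[O-] | intermediate (not isolated)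
17 | methyl (2E)-3-[trans-3-(3,5-dimethoxy-2,4-dimethylphenyl)-6-methoxy-4-methyl-2,3-dihydro-1-benzofuran-2-yl]prop-2-enoate (racemic; 2S,3R enantiomer drawn) | COC(=O)/C=C/[C@@H]1Oc2cc(OC)cc(C)c2[C@H]1c1cc(OC)c(C)c(OC)c1C | intermediate
18 | methyl (2E)-3-[3-(3,5-dimethoxy-2,4-dimethylphenyl)-6-methoxy-4-methyl-1-benzofuran-2-yl]prop-2-enoate | COC(=O)/C=C/c1oc2cc(OC)cc(C)c2c1-c1cc(OC)c(C)c(OC)c1C | intermediate
19 | methyl 3-[3-(3,5-dimethoxy-2,4-dimethylphenyl)-6-methoxy-4-methyl-1-benzofuran-2-yl]propanoate | COC(=O)CCc1oc2cc(OC)cc(C)c2c1-c1cc(OC)c(C)c(OC)c1C | intermediate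
20 | 3-[3-(3,5-dihydroxy-2,4-dimethylphenyl)-6-hydroxy-4-methyl-1-benzofuran-2-yl]propanoic acid | OC(=O)CCc1oc2cc(O)cc(C)c2c1-c1cc(O)c(C)c(O)c1C | intermediate (not isolated)
21 | talarominine A, methyl 3-[3-(3,5-dihydroxy-2,4-dimethylphenyl)-6-hydroxy-4-methyl-1-benzofuran-2-yl]propanoate | COC(=O)CCc1oc2cc(O)cc(C)c2c1-c1cc(O)c(C)c(O)c1C | target

**Count**

Total step count: 11.
Longest linear sequence: 9 steps (1, 2, 3, 5, 6, 8, 9, 10, 11).

**Steps most likely to fail**

1. Step 8. The ambident allylic ylide may add through its γ-carbon, the allylic sulfonium salt may alkylate the phenoxide oxygen of 11, or the ylide may condense with its own enoate faster than it captures 15. The fallback sets out from 11 and keeps the annulation but uses the commercial, isolable ylide ethyl (dimethyl-λ4-sulfanylidene)acetate (Cs2CO3, CH2Cl2, rt). Quinone methide 15 should take it up to give the betaine 2-[2-(dimethylsulfonio)-1-(3,5-dimethoxy-2,4-dimethylphenyl)-3-ethoxy-3-oxopropyl]-5-methoxy-3-methylphenolate F1, which closes to ethyl trans-3-(3,5-dimethoxy-2,4-dimethylphenyl)-6-methoxy-4-methyl-2,3-dihydro-1-benzofuran-2-carboxylate F2. DDQ (dioxane, 80 °C) should then give ethyl 3-(3,5-dimethoxy-2,4-dimethylphenyl)-6-methoxy-4-methyl-1-benzofuran-2-carboxylate F3, and i-Bu2AlH (CH2Cl2, −78 → 0 °C) the alcohol [3-(3,5-dimethoxy-2,4-dimethylphenyl)-6-methoxy-4-methyl-1-benzofuran-2-yl]methanol F4. MnO2 (CH2Cl2, rt) should give the aldehyde 3-(3,5-dimethoxy-2,4-dimethylphenyl)-6-methoxy-4-methyl-1-benzofuran-2-carbaldehyde F5, and Wittig olefination with Ph3P=CHCO2Me (toluene, 80 °C) the E-enoate 18, where the route is rejoined.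

2. Step 9. Single-electron oxidation of the two electron-rich aryl rings by DDQ may outrun hydride abstraction from the hindered C3–H, so that conversion stalls or quinone adducts form. The fallback is redox-neutral and sets out from 17. LiN(i-Pr)2 (THF/DMPU, −78 °C) removes the C2 proton, which is γ to the ester, to give the lithium dienolate lithium 3-[3-(3,5-dimethoxy-2,4-dimethylphenyl)-6-methoxy-4-methyl-1-benzofuran-2(3H)-ylidene]-1-methoxyprop-1-en-1-olate F6. Kinetic protonation at the α-carbon (AcOH, −78 °C) gives the deconjugated exocyclic enol ether methyl 3-[3-(3,5-dimethoxy-2,4-dimethylphenyl)-6-methoxy-4-methyl-1-benzofuran-2(3H)-ylidene]propanoate F7. A catalytic amount of TsOH (CH2Cl2, rt) then moves the C3 hydrogen to the exocyclic carbon (enol ether to aromatic furan tautomerisation) and delivers 19, so that steps 9 and 10 are both bypassed.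

3. Step 5. The aryllithium may deprotonate the ortho-methyl group of the deactivated, poorly soluble phenoxide aldehyde in place of adding to it, and the product may ionise during work-up. The fallback sets out from 5 and 6: aryllithium 8 (from 5, n-BuLi, THF, −78 °C) is added to the phenol-free aldehyde 6 to give (2,4-dimethoxy-6-methylphenyl)(3,5-dimethoxy-2,4-dimethylphenyl)methanol F8. MnO2 (CH2Cl2, rt) oxidises it to the benzophenone (2,4-dimethoxy-6-methylphenyl)(3,5-dimethoxy-2,4-dimethylphenyl)methanone F9. BCl3 (CH2Cl2, −78 → 0 °C) cleaves the single methoxy group ortho to the carbonyl to give (3,5-dimethoxy-2,4-dimethylphenyl)(2-hydroxy-4-methoxy-6-methylphenyl)methanone F10, and LiAlH4 (THF, 0 °C) reduces the ketone to benzhydrol 10, where the route is rejoined.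

**Further compounds**

F1 | step 8 | 2-[2-(dimethylsulfonio)-1-(3,5-dimethoxy-2,4-dimethylphenyl)-3-ethoxy-3-oxopropyl]-5-methoxy-3-methylphenolate (betaine, diastereomer mixture) | C[S+](C)C(C(=O)OCC)C(c1cc(OC)c(C)c(OC)c1C)c1c(C)cc(OC)cc1[O-]
F2 | step 8 | ethyl trans-3-(3,5-dimethoxy-2,4-dimethylphenyl)-6-methoxy-4-methyl-2,3-dihydro-1-benzofuran-2-carboxylate (racemic, one enantiomer drawn) | CCOC(=O)[C@@H]1Oc2cc(OC)cc(C)c2[C@H]1c1cc(OC)c(C)c(OC)c1C
F3 | step 8 | ethyl 3-(3,5-dimethoxy-2,4-dimethylphenyl)-6-methoxy-4-methyl-1-benzofuran-2-carboxylate | CCOC(=O)c1oc2cc(OC)cc(C)c2c1-c1cc(OC)c(C)c(OC)c1C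
F4 | step 8 | [3-(3,5-dimethoxy-2,4-dimethylphenyl)-6-methoxy-4-methyl-1-benzofuran-2-yl]methanol | OCc1oc2cc(OC)cc(C)c2c1-c1cc(OC)c(C)c(OC)c1C
F5 | step 8 | 3-(3,5-dimethoxy-2,4-dimethylphenyl)-6-methoxy-4-methyl-1-benzofuran-2-carbaldehyde | O=Cc1oc2cc(OC)cc(C)c2c1-c1cc(OC)c(C)c(OC)c1C
F6 | step 9 | lithium 3-[3-(3,5-dimethoxy-2,4-dimethylphenyl)-6-methoxy-4-methyl-1-benzofuran-2(3H)-ylidene]-1-methoxyprop-1-en-1-olate (racemic, alkene geometries not defined) | [Li+].COC([O-])=CC=C1Oc2cc(OC)cc(C)c2C1c1cc(OC)c(C)c(OC)c1C
F7 | step 9 | methyl 3-[3-(3,5-dimethoxy-2,4-dimethylphenyl)-6-methoxy-4-methyl-1-benzofuran-2(3H)-ylidene]propanoate (racemic, alkene geometry not defined) | COC(=O)CC=C1Oc2cc(OC)cc(C)c2C1c1cc(OC)c(C)c(OC)c1C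
F8 | step 5 | (2,4-dimethoxy-6-methylphenyl)(3,5-dimethoxy-2,4-dimethylphenyl)methanol (racemic) | COc1cc(C)c(C(O)c2cc(OC)c(C)c(OC)c2C)c(OC)c1
F9 | step 5 | (2,4-dimethoxy-6-methylphenyl)(3,5-dimethoxy-2,4-dimethylphenyl)methanone | COc1cc(C)c(C(=O)c2cc(OC)c(C)c(OC)c2C)c(OC)c1
F10 | step 5 | (3,5-dimethoxy-2,4-dimethylphenyl)(2-hydroxy-4-methoxy-6-methylphenyl)methanone | COc1cc(C)c(C(=O)c2cc(OC)c(C)c(OC)c2C)c(O)c1
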